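The readings were generated by integration on assumed constants, and the scatter is random.

**Early minutes.** In the first minutes of Monday's run the target climbs along a nearly straight line, so we ask how long one catalyst takes per target made.

- Monday's: substrate 0.050 M; gas 2.3 mM (held); free catalyst 1 mM; run made earlier
- flask: substrate 0.050 M; gas 2.3 mM (held); free catalyst 0.50 mM; time 30 min

Monday's run (percent of the substrate charged): time / min: target / % = 0.200: 0.2; 0.667: 0.5; 1.00: 1.5; 1.50: 2.6; 2.50: 4.5; 3.00: 5.1

(scatter of a reading: 0.5 percentage points)

* amount of target in percent of the substrate charged, at 6.0 min, 15 min and 30 min

- what was read earlier has a scatter of 0.5 percentage points, one standard deviation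
- at the start none of the gas is in solution
- no earlier run changes the charge of free catalyst; that part of a forecast is a guess

**Round time.** Between 0.667 min and 3.00 min Monday's target rose 4.6 percentage points. Shared out over 1 mM of free catalyst and 0.050 M of substrate, that gives 1.01 min as the round time, the minutes one catalyst needs for one target, the inverse of the turnover frequency. It rests on two readings, each with a scatter of 0.5 points.

**Turned round.** The opposite outcome is a curve that flattens inside the run, as it must if the substrate is used up by 30 min. In this flask one round of the charged catalyst makes 1.00 % of the substrate charge, so the charge needs 100 rounds, and fitting them into 30 min takes a round of 0.300 min. The round read from Monday's run is longer. Counted at that round, this flask's charge lasts 101 min, and the run covers a third of that.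

**Our count.** No earlier run changes the catalyst, so we guess that the round time holds at [free catalyst] = 0.50 mM. We also guess that falling [substrate] doesn't lengthen it, for Monday's run stopped at 5.1 % made. Our count for this flask is then 5.92 %, 14.8 % and 29.6 %, taken from zero, since the lag read off Monday's run, 0.413 min, is shorter than a round.

**The forecast.** The forecast gives 5.2 %, 12.5 % and 22 %, which at 30 min is less than our count. It says: “I shade the later values down slightly for possible deactivation.”

**The flask.** It gave 5.90 %, 15.0 % and 29.6 %.

    free catalyst + target → free catalyst + over-reaction product (k = 0.310 L mol⁻¹ s⁻¹)
    free catalyst ⇌ dormant form (K = 1.50, k = 5.60 × 10⁻⁵ s⁻¹)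
    reagent + catalyst intermediate A ⇌ catalyst intermediate B (K = 1200 L mol⁻¹, k = 37.0 L mol⁻¹ s⁻¹)
    catalyst intermediate B → catalyst intermediate C (k = 0.0550 s⁻¹)
    catalyst intermediate C → free catalyst + target (k = 0.0710 s⁻¹)
    substrate + free catalyst → catalyst intermediate A (k = 3.10 L mol⁻¹ s⁻¹)
    gas ⇌ reagent, rate k7*(csat - [reagent]) (kL = 0.330 s⁻¹)

**Step by step.** In this flask, between 3.00 min and 30.0 min, [reagent] stood at 0.00228 M while substrate fell from 96.3 % to 68.9 %, catalyst intermediate C stood at 24.5 % and then 23.1 % of the catalyst, and on average each charged catalyst took 1.01 min per target standing at 30 min, the round time read on Monday being 1.01 min. By 300 min, past the 101 min of the count, this flask held substrate at 0 %, and free catalyst had turned target into over-reaction product, leaving 25.1 % target and 74.9 % over-reaction product.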